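**Remarks on the chemistry.** Germacrane numbering (C1–C15) is used for the target and all ten-membered intermediates. Read from the SMILES, the target is (4R,5R,6S,7R,8R,9S) with a (2R,3S) side chain, and C2 and C9 are cis on C1=C10 (E by the sequence rule only because of the ester). The descriptors at C6 and C7 change along the route by priority alone while the spatial arrangement stays that of the target; the SMILES strings are authoritative. Diene 2 is sold as an E/Z mixture of which only the E isomer reacts.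

## The problem

The skeleton is a cyclodecane carrying two trisubstituted double-bond equivalents of opposite geometry: the C1=C10 enoate (ring carbons C2 and C9 cis) and the C4–C5 epoxide, which derives from an E alkene. Six contiguous stereocentres (C4 to C9) sit on one half of this flexible ring: the trans-fused α-methylene-γ-butyrolactone at C6/C7, two differently acylated oxygens at C8 and C9 that are cis to each other and to H-7, and the epoxide. End-to-end closure of a ten-membered ring is costly in entropy and transannular strain, and both ring alkenes would first have to be made with defined geometry in an open chain. Once the ring exists, its crossed conformation exposes only the outer face of each π system, so C6/C7 can control C8, C9, C4 and C5; the remote (2R,3S)-chlorohydrin ester needs reagent control. The feature that makes the key step possible is that the C9 oxygen is 1,5-related to the C4=C5 alkene across the C6–C7 bond, while C9, C10, C1, C2, C3 and C4 can form a cyclohexene in which the cis C1=C10 bond is the natural geometry. The fragile groups are the α-methylene lactone and the 2-(1-acetoxyalkyl)acrylate (Michael and SN2' acceptors), the epoxide (acid-triggered transannular cyclisation), the chlorohydrin (base closes it to an epoxide), the vicinal esters (acyl migration) and the ring 1,5-diene (Cope rearrangement on heating).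

## Retrosynthesis

**Epoxide last.** The C4–O and C5–O bonds of target 33 are cut to give triene lactone 32. In 32 the C4=C5 bond is the only electron-rich alkene, and the epoxide is the most acid-labile group, so it should be made after every acidic or oxidative step. The forward step needs attack on the outer face of C4=C5.

**Lactone and C14 ester by oxidation state.** The lactone C12–O6 bond and the ester at C14 are traced to three hydroxyl groups in 29 (C6, C12, C14), masked in 27 as a PMB ether and two silyl ethers. Both electrophilic acrylate units are thus kept as allylic ethers through all organometallic and basic steps. The forward steps need chemoselective oxidation of two primary allylic alcohols beside a secondary one.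

**The two esters.** The C9 acetate and the C8 ester are cut back to α-hydroxy ketone 17 and acid 23. A ketone at C9 distinguishes the two oxygens without protecting groups: O8 is acylated first (25), the ketone is reduced from the ring periphery (26) and O9 is acetylated (27). Acid 23 comes from (E)-2-methylbut-2-en-1-ol 18 by asymmetric epoxidation (19), oxidation (20) and opening with HCl with inversion at C3 (21).

**Key disconnection.** In 17 the C6–C7 bond is cut while C4–C9 is reconnected (retro oxy-Cope) and the C8 hydroxyl is removed (retro enolate oxygenation), which gives cyclohexenol 15. Cuts at C6–C7 alone, C9–C10 or C1–C2 give open chains in which both trisubstituted alkenes must be built separately and the ring closed against entropy. The other oxy-Cope mapping (ketone at C6) would place the E-4,5 alkene inside a six-membered ring. The precursor 15 has no medium ring and only two stereocentres, of which the quaternary C4 controls the outcome. The forward reaction must pass through one chair, keep the E geometry of both alkenyl groups, and oxygenate the enolate on its outer face.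

**Carbinol.** The C8–C9 bond of 15 is cut to enone 9 and dienylstannane 13 (as its lithium derivative 14). The 1,2-addition must come from the methyl face of C4.

**Enone.** In 9 the C14 carbon is removed (Morita–Baylis–Hillman, 8 from 7), the enol ether is traced through alkenylboronate 5 to aldehyde 4, and 4 is opened by a Diels–Alder cut (bonds C2–C3 and C4–C9) to methacrolein 1 and silyloxydiene 2. One catalytic step sets the quaternary centre, the ring, the cis alkene and the C9 oxygen.

**Stannane.** 13 is cut at C7–C11 to bromide 11 (from 2-bromoallyl alcohol 10) and bis-stannane 12.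

## Roads not taken

Alternative 1: The most obvious cut is C6–C7 alone in an open chain. The forward key step would be an intramolecular Barbier/Nozaki–Hiyama–Kishi allylation (CrCl2) of the C6 aldehyde by the 2-(bromomethyl)enoate of seco compound A1, closing the ring and forming the methylene lactone together. A1 needs a twelve-carbon chain with a stereodefined ring-cis enoate next to the C8/C9 diol and an E enal, all made linearly. The closure is entropically disfavoured, and its C6/C7 sense rests on a macrocyclic transition state next to the C8 stereocentre. The chosen plan takes the cis alkene for free from a cyclohexene and gets ring, E alkene and C6/C7 from a unimolecular chair.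

Alternative 2: Cut C9–C10. The forward key step would be an intramolecular Nozaki–Hiyama–Kishi coupling (CrCl2, NiCl2 cat.) of the α-iodoenoate with the C9 aldehyde of A2. The lactone and C6–C8 must first be built on an acyclic chain by separate stereoselective steps. The electron-poor α-ester alkenylchromium is a poor nucleophile, the C9 configuration is weakly controlled, and the methylene lactone must survive CrCl2. It spends more steps before the ring exists and gains only one stereocentre in the key step.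

Alternative 3: Skeleton first. A bare germacranolide such as parthenolide A3 is oxidised with SeO2 at C14 with isomerisation of the 1(10) bond, giving A4, and the C9 and C8 oxygens are then added by C–H oxidation. C9 is allylic but competes with C2, C3 and C15. C8 is an unactivated methylene with no directing group nearby, and the cis-8,9 relationship would have no control element. The chosen plan installs both oxygens through the enolate that the ring expansion produces anyway.

Key step: step 10

## Route

Step 1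
Reactants: 1 methacrolein; 2 (E)-1-(trimethylsilyloxy)buta-1,3-diene
Product: 4 (1R,2S)-2-hydroxy-1-methylcyclohex-3-ene-1-carbaldehyde, via silyl ether 3 (not isolated)
Conditions: (R)-N-(p-tolylsulfonyl)tryptophan-derived B-butyl-1,3,2-oxazaborolidin-5-one (20 mol%), CH2Cl2, −78 °C; then 1 M HCl, THF, 0 °C
Reagents that add atoms: none
Why: Catalytic enantioselective Diels–Alder reaction; the 1-silyloxy group directs C9 next to C4, and the catalyst enantiomer is chosen so that the diene adds to the Si face of C2 of the boron-bound enal (priorities CHO > CH2 > CH3), which sets the R quaternary centre. Endo addition puts the oxygen cis to CHO, but this centre is erased in step 4, so the exo isomer converges.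

Step 2
Reactants: 4 (1R,2S)-2-hydroxy-1-methylcyclohex-3-ene-1-carbaldehyde
Product: 5 (1S,6S)-6-methyl-6-[(E)-2-(4,4,5,5-tetramethyl-1,3,2-dioxaborolan-2-yl)ethenyl]cyclohex-2-en-1-ol
Conditions: Cl2CHBpin, CrCl2, LiI, THF, 25 °C
Reagents that add atoms: 2-(dichloromethyl)-4,4,5,5-tetramethyl-1,3,2-dioxaborolane, ClC(Cl)B1OC(C)(C)C(C)(C)O1
Why: Takai–Utimoto boron olefination; the geminal dichromium reagent tolerates the free hydroxyl and gives the E alkenylboronate even from a neopentyl-type aldehyde.

Step 3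
Reactants: 5 (1S,6S)-6-methyl-6-[(E)-2-(4,4,5,5-tetramethyl-1,3,2-dioxaborolan-2-yl)ethenyl]cyclohex-2-en-1-ol
Product: 6 (1S,6S)-6-[(E)-2-(4-methoxybenzyloxy)ethenyl]-6-methylcyclohex-2-en-1-ol
Conditions: Cu(OAc)2 (2 equiv), Et3N, 4-methoxybenzyl alcohol (excess), 4 Å molecular sieves, air, 25 °C
Reagents that add atoms: 4-methoxybenzyl alcohol, COc1ccc(CO)cc1
Why: Chan–Lam-type oxidative C–O coupling of an alkenylboronate with an alcohol, which retains the alkene geometry; the ring hydroxyl cannot reach the E alkenyl carbon and is outcompeted by the excess alcohol.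

Step 4
Reactants: 6 (1S,6S)-6-[(E)-2-(4-methoxybenzyloxy)ethenyl]-6-methylcyclohex-2-en-1-ol
Product: 7 (S)-6-[(E)-2-(4-methoxybenzyloxy)ethenyl]-6-methylcyclohex-2-en-1-one
Conditions: Dess–Martin periodinane, NaHCO3, CH2Cl2, 0 °C
Reagents that add atoms: none
Why: Dess–Martin oxidation of the allylic alcohol under buffered conditions that spare the enol ether; both C9 epimers from step 1 converge here.

Step 5
Reactants: 7 (S)-6-[(E)-2-(4-methoxybenzyloxy)ethenyl]-6-methylcyclohex-2-en-1-one
Product: 8 (S)-2-(hydroxymethyl)-6-[(E)-2-(4-methoxybenzyloxy)ethenyl]-6-methylcyclohex-2-en-1-one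
Conditions: aqueous CH2O, DMAP (0.3 equiv), THF/H2O, 25 °C
Reagents that add atoms: formaldehyde, C=O
Why: Morita–Baylis–Hillman hydroxymethylation of a cyclohexenone; the quaternary α' carbon cannot enolise and does not hinder β-attack by DMAP.

Step 6
Reactants: 8 (S)-2-(hydroxymethyl)-6-[(E)-2-(4-methoxybenzyloxy)ethenyl]-6-methylcyclohex-2-en-1-one
Product: 9 (S)-6-[(E)-2-(4-methoxybenzyloxy)ethenyl]-6-methyl-2-[(triisopropylsilyloxy)methyl]cyclohex-2-en-1-one
Conditions: i-Pr3SiCl, imidazole, DMF, 25 °C
Reagents that add atoms: chlorotriisopropylsilane, CC(C)[Si](Cl)(C(C)C)C(C)C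
Why: Silylation; the bulky triisopropylsilyl group is chosen because it should not migrate to the neighbouring C9 alkoxide generated in step 10.

Step 7
Reactants: 10 2-bromoprop-2-en-1-ol
Product: 11 [(2-bromoprop-2-en-1-yl)oxy](tert-butyl)dimethylsilane
Conditions: t-BuMe2SiCl, imidazole, CH2Cl2, 0 °C
Reagents that add atoms: tert-butylchlorodimethylsilane, CC(C)(C)[Si](C)(C)Cl
Why: Standard silylation of a primary alcohol.

Step 8
Reactants: 11 [(2-bromoprop-2-en-1-yl)oxy](tert-butyl)dimethylsilane; 12 (E)-1,2-bis(tributylstannyl)ethene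
Product: 13 tert-butyldimethyl{[(3E)-2-methylidene-4-(tributylstannyl)but-3-en-1-yl]oxy}silane
Conditions: Pd(PPh3)4 (5 mol%), toluene, 90 °C, 12 in threefold excess
Reagents that add atoms: none
Why: Stille coupling with retention of the E geometry; the excess of the bis-stannane limits the reaction to one coupling.

Step 9
Reactants: 13 tert-butyldimethyl{[(3E)-2-methylidene-4-(tributylstannyl)but-3-en-1-yl]oxy}silane; 9 (S)-6-[(E)-2-(4-methoxybenzyloxy)ethenyl]-6-methyl-2-[(triisopropylsilyloxy)methyl]cyclohex-2-en-1-one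
Product: 15 (1R,6S)-1-[(1E)-3-[(tert-butyldimethylsilyloxy)methyl]buta-1,3-dien-1-yl]-6-[(E)-2-(4-methoxybenzyloxy)ethenyl]-6-methyl-2-[(triisopropylsilyloxy)methyl]cyclohex-2-en-1-ol, via dienyllithium 14 (not isolated)
Conditions: 13, n-BuLi, THF, −78 °C; then 9, −78 °C; aqueous NH4Cl
Reagents that add atoms: none
Why: Tin–lithium exchange with retention, then 1,2-addition of the hard alkenyllithium to the enone. The nucleophile should enter anti to the pseudo-axial alkoxyvinyl group and gauche only to the C4 methyl, which gives the trans-dialkenyl carbinol (1R).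

Step 10
Reactants: 15 (1R,6S)-1-[(1E)-3-[(tert-butyldimethylsilyloxy)methyl]buta-1,3-dien-1-yl]-6-[(E)-2-(4-methoxybenzyloxy)ethenyl]-6-methyl-2-[(triisopropylsilyloxy)methyl]cyclohex-2-en-1-ol
Product: 17 (6R,7R,8R)-12-(tert-butyldimethylsilyloxy)-8-hydroxy-6-(4-methoxybenzyloxy)-14-(triisopropylsilyloxy)germacra-1(10)Z,4E,11(13)-trien-9-one, via potassium dienolate 16 (not isolated)
Conditions: KH, 18-crown-6, THF, 0 to 25 °C; then −78 °C, trans-2-(phenylsulfonyl)-3-phenyloxaziridine; aqueous NH4Cl
Reagents that add atoms: 2-(phenylsulfonyl)-3-phenyloxaziridine, O=S(=O)(c1ccccc1)N1OC1c1ccccc1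
Why: The potassium alkoxide of 15 is a 3-oxido-1,5-diene (C7=C8–C9–C4–C5=C6) and should undergo the anion-accelerated [3,3]-sigmatropic shift (anionic oxy-Cope rearrangement), breaking C4–C9 and forming C6–C7; the closest known type is the four-carbon ring expansion of trans-1,2-dialkenylcyclohexanols to cyclodec-5-enones with in situ oxidation of the enolate. The ten-membered ring is thus formed by ring expansion through a chair-like six-centre transition state, not by end-to-end closure; in this chair the cyclohexene bridge atoms C10 and C3 are equatorial and the C4 methyl and the oxido group axial. Because both alkenyl groups are E, the C6 oxygen and the C11 unit at C7 are pseudo-equatorial, which gives the trans relationship of the future lactone; the absolute sense is transferred from the S quaternary centre C4, which is destroyed. The equatorial C3 makes the new C4=C5 bond E, and C1=C10 stays cis because it was part of the six-membered ring. A boat, or reaction of a Z enol ether, would meet a 1,3-diaxial clash with the C4 methyl, and the competing shift through the ring alkene needs a bicyclo[2.2.2]-like boat, so the chair through the dienyl group should prevail. Enolate 16 keeps the crossed conformation of the transition state, in which the inner face of C8=C9 is covered by the transannular C4=C5 bond, so the oxaziridine should deliver oxygen to the outer face and set the 8R hydroxyl cis to H-7. C8 is the only nucleophilic carbon of the cross-conjugated enolate. Any C9 epimer of 15 should converge, since C9 becomes trigonal and the chair with C3 equatorial and the oxido group equatorial is open to it.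

Step 11
Reactants: 18 (E)-2-methylbut-2-en-1-ol
Product: 19 [(2R,3R)-2,3-dimethyloxiran-2-yl]methanol
Conditions: Ti(OiPr)4 (10 mol%), D-(−)-diisopropyl tartrate (12 mol%), t-BuOOH, 4 Å molecular sieves, CH2Cl2, −20 °C
Reagents that add atoms: tert-butyl hydroperoxide, CC(C)(C)OO
Why: Sharpless asymmetric epoxidation; the D-(−)-tartrate delivers oxygen to the face opposite to that used by the L-(+)-tartrate, which gives (2S,3S) epoxides from E-configured allylic alcohols of this type, so 2R,3R is expected.

Step 12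
Reactants: 19 [(2R,3R)-2,3-dimethyloxiran-2-yl]methanol
Product: 20 (2S,3R)-2,3-dimethyloxirane-2-carboxylic acid
Conditions: RuCl3·xH2O (2 mol%), NaIO4, CCl4/MeCN/H2O, 0 to 25 °C
Reagents that add atoms: water, O
Why: RuO4-catalysed oxidation of an epoxy alcohol to the glycidic acid leaves the epoxide intact; the C2 descriptor changes by priority only.

Step 13
Reactants: 20 (2S,3R)-2,3-dimethyloxirane-2-carboxylic acid
Product: 21 (2R,3S)-3-chloro-2-hydroxy-2-methylbutanoic acid
Conditions: HCl (4 M in 1,4-dioxane), Et2O, 0 °C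
Reagents that add atoms: hydrogen chloride, Cl
Why: Acid-promoted epoxide opening; chloride attacks the secondary C3 with inversion (SN2), because C2 is tertiary and deactivated by the carboxyl group.

Step 14
Reactants: 21 (2R,3S)-3-chloro-2-hydroxy-2-methylbutanoic acid
Product: 23 (2R,3S)-3-chloro-2-methyl-2-(triethylsilyloxy)butanoic acid, via bis-silyl derivative 22 (not isolated)
Conditions: Et3SiOTf (2.3 equiv), 2,6-lutidine, CH2Cl2, −78 to 0 °C; then K2CO3, THF/H2O, 0 °C; citric acid to pH 4
Reagents that add atoms: triethylsilyl trifluoromethanesulfonate, CC[Si](CC)(CC)OS(=O)(=O)C(F)(F)F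
Why: Exhaustive silylation followed by selective hydrolysis of the labile silyl ester; the silyl ether blocks self-acylation and epoxide closure in step 15.

Step 15
Reactants: 17 (6R,7R,8R)-12-(tert-butyldimethylsilyloxy)-8-hydroxy-6-(4-methoxybenzyloxy)-14-(triisopropylsilyloxy)germacra-1(10)Z,4E,11(13)-trien-9-one; 23 (2R,3S)-3-chloro-2-methyl-2-(triethylsilyloxy)butanoic acid
Product: 25 (6R,7S,8R)-12-(tert-butyldimethylsilyloxy)-8-[(2R,3S)-3-chloro-2-methyl-2-(triethylsilyloxy)butanoyloxy]-6-(4-methoxybenzyloxy)-14-(triisopropylsilyloxy)germacra-1(10)Z,4E,11(13)-trien-9-one, via mixed anhydride 24 (not isolated)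
Conditions: 23, 2,4,6-trichlorobenzoyl chloride, Et3N, toluene, 25 °C; then 17, DMAP, toluene, 25 to 40 °C
Reagents that add atoms: none
Why: Yamaguchi esterification of the only free hydroxyl; the acid has no α-hydrogen, so base can neither eliminate HCl nor epimerise it.

Step 16
Reactants: 25 (6R,7S,8R)-12-(tert-butyldimethylsilyloxy)-8-[(2R,3S)-3-chloro-2-methyl-2-(triethylsilyloxy)butanoyloxy]-6-(4-methoxybenzyloxy)-14-(triisopropylsilyloxy)germacra-1(10)Z,4E,11(13)-trien-9-one
Product: 26 (6R,7S,8R,9S)-12-(tert-butyldimethylsilyloxy)-8-[(2R,3S)-3-chloro-2-methyl-2-(triethylsilyloxy)butanoyloxy]-6-(4-methoxybenzyloxy)-14-(triisopropylsilyloxy)germacra-1(10)Z,4E,11(13)-trien-9-ol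
Conditions: NaBH4, CeCl3·7H2O, MeOH/THF, −78 °C
Reagents that add atoms: none
Why: Luche 1,2-reduction of the enone; hydride should enter on the outer face of the carbonyl, anti to the transannular C4=C5 bond, which gives the 9S alcohol cis to the C8 oxygen. The low temperature suppresses acyl migration.

Step 17
Reactants: 26 (6R,7S,8R,9S)-12-(tert-butyldimethylsilyloxy)-8-[(2R,3S)-3-chloro-2-methyl-2-(triethylsilyloxy)butanoyloxy]-6-(4-methoxybenzyloxy)-14-(triisopropylsilyloxy)germacra-1(10)Z,4E,11(13)-trien-9-ol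
Product: 27 (6R,7S,8R,9S)-9-acetoxy-12-(tert-butyldimethylsilyloxy)-8-[(2R,3S)-3-chloro-2-methyl-2-(triethylsilyloxy)butanoyloxy]-6-(4-methoxybenzyloxy)-14-(triisopropylsilyloxy)germacra-1(10)Z,4E,11(13)-triene
Conditions: Ac2O, pyridine, DMAP (cat.), CH2Cl2, 0 °C
Reagents that add atoms: acetic anhydride, CC(=O)OC(C)=O
Why: Fast acetylation of the only free hydroxyl outruns 1,2-acyl migration.

Step 18
Reactants: 27 (6R,7S,8R,9S)-9-acetoxy-12-(tert-butyldimethylsilyloxy)-8-[(2R,3S)-3-chloro-2-methyl-2-(triethylsilyloxy)butanoyloxy]-6-(4-methoxybenzyloxy)-14-(triisopropylsilyloxy)germacra-1(10)Z,4E,11(13)-triene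
Product: 28 (6R,7S,8R,9S)-9-acetoxy-12-(tert-butyldimethylsilyloxy)-8-[(2R,3S)-3-chloro-2-methyl-2-(triethylsilyloxy)butanoyloxy]-14-(triisopropylsilyloxy)germacra-1(10)Z,4E,11(13)-trien-6-ol
Conditions: DDQ, CH2Cl2/pH 7 buffer, 0 °C
Reagents that add atoms: none
Why: Oxidative cleavage of the 4-methoxybenzyl ether under neutral conditions; silyl ethers, esters and the alkenes are inert.

Step 19
Reactants: 28 (6R,7S,8R,9S)-9-acetoxy-12-(tert-butyldimethylsilyloxy)-8-[(2R,3S)-3-chloro-2-methyl-2-(triethylsilyloxy)butanoyloxy]-14-(triisopropylsilyloxy)germacra-1(10)Z,4E,11(13)-trien-6-ol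
Product: 29 (6R,7S,8R,9S)-9-acetoxy-8-[(2R,3S)-3-chloro-2-hydroxy-2-methylbutanoyloxy]germacra-1(10)Z,4E,11(13)-triene-6,12,14-triol
Conditions: HF·pyridine, pyridine, THF, 0 to 25 °C
Reagents that add atoms: none
Why: Buffered fluoride-mediated cleavage of all three silyl ethers without base, so the chlorohydrin is not closed to an epoxide; the crude product is oxidised at once to limit acetyl migration from O9 to O14.

Step 20
Reactants: 29 (6R,7S,8R,9S)-9-acetoxy-8-[(2R,3S)-3-chloro-2-hydroxy-2-methylbutanoyloxy]germacra-1(10)Z,4E,11(13)-triene-6,12,14-triol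
Product: 31 (6R,7S,8R,9S)-9-acetoxy-8-[(2R,3S)-3-chloro-2-hydroxy-2-methylbutanoyloxy]germacra-1(10)E,4E,11(13)-trien-12,6-olid-14-oic acid, via lactone aldehyde 30 (not isolated)
Conditions: PhI(OAc)2, TEMPO (20 mol%), CH2Cl2, 25 °C; then NaClO2, NaH2PO4, 2-methylbut-2-ene, t-BuOH/H2O, 0 °C
Reagents that add atoms: sodium chlorite, [Na+].[O-]Cl=O
Why: TEMPO/PhI(OAc)2 oxidises the two primary allylic alcohols in preference to the secondary C6 hydroxyl; the C12 aldehyde is trapped by that hydroxyl as a lactol and oxidised on to the trans-fused methylene lactone (oxidative lactonisation of a 1,4-diol). The remaining C14 enal is taken to the acid by Pinnick oxidation with a hypochlorite scavenger.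

Step 21
Reactants: 31 (6R,7S,8R,9S)-9-acetoxy-8-[(2R,3S)-3-chloro-2-hydroxy-2-methylbutanoyloxy]germacra-1(10)E,4E,11(13)-trien-12,6-olid-14-oic acid
Product: 32 methyl (6R,7S,8R,9S)-9-acetoxy-8-[(2R,3S)-3-chloro-2-hydroxy-2-methylbutanoyloxy]germacra-1(10)E,4E,11(13)-trien-12,6-olid-14-oate
Conditions: Me3SiCHN2, MeOH/toluene, 0 °C, short reaction time; AcOH quench
Reagents that add atoms: (trimethylsilyl)diazomethane, C[Si](C)(C)C=[N+]=[N-]
Why: Methyl ester formation under neutral conditions; protonation of the diazoalkane by the acid is much faster than its dipolar cycloaddition to the methylene lactone at 0 °C.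

Step 22
Reactants: 32 methyl (6R,7S,8R,9S)-9-acetoxy-8-[(2R,3S)-3-chloro-2-hydroxy-2-methylbutanoyloxy]germacra-1(10)E,4E,11(13)-trien-12,6-olid-14-oate
Product: 33 methyl (4R,5R,6S,7R,8R,9S)-9-acetoxy-8-[(2R,3S)-3-chloro-2-hydroxy-2-methylbutanoyloxy]-4,5-epoxygermacra-1(10)E,11(13)-dien-12,6-olid-14-oate (target)
Conditions: 3-chloroperbenzoic acid, NaHCO3, CH2Cl2, 0 °C
Reagents that add atoms: 3-chloroperbenzoic acid, OOC(=O)c1cccc(Cl)c1
Why: Prilezhaev epoxidation of the only electron-rich alkene (C1=C10 and C11=C13 are conjugated to carbonyl groups). In the crossed conformation held by the trans-lactone the inner face of C4=C5 is covered by the ring, so the peracid should attack the outer face and give the 4R,5R epoxide; bicarbonate protects the product from acid.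

## Compound list

1 | methacrolein | CC(=C)C=O | starting material
2 | (E)-1-(trimethylsilyloxy)buta-1,3-diene | C=C/C=C/O[Si](C)(C)C | starting material
3 | (1R,2S)-1-methyl-2-(trimethylsilyloxy)cyclohex-3-ene-1-carbaldehyde | C[Si](C)(C)O[C@H]1C=CCC[C@@]1(C)C=O | intermediate
4 | (1R,2S)-2-hydroxy-1-methylcyclohex-3-ene-1-carbaldehyde | O[C@H]1C=CCC[C@@]1(C)C=O | intermediate
5 | (1S,6S)-6-methyl-6-[(E)-2-(4,4,5,5-tetramethyl-1,3,2-dioxaborolan-2-yl)ethenyl]cyclohex-2-en-1-ol | O[C@H]1C=CCC[C@@]1(C)/C=C/B1OC(C)(C)C(C)(C)O1 | intermediate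
6 | (1S,6S)-6-[(E)-2-(4-methoxybenzyloxy)ethenyl]-6-methylcyclohex-2-en-1-ol | O[C@H]1C=CCC[C@@]1(C)/C=C/OCc1ccc(OC)cc1 | intermediate
7 | (S)-6-[(E)-2-(4-methoxybenzyloxy)ethenyl]-6-methylcyclohex-2-en-1-one | O=C1C=CCC[C@@]1(C)/C=C/OCc1ccc(OC)cc1 | intermediate
8 | (S)-2-(hydroxymethyl)-6-[(E)-2-(4-methoxybenzyloxy)ethenyl]-6-methylcyclohex-2-en-1-one | O=C1C(CO)=CCC[C@@]1(C)/C=C/OCc1ccc(OC)cc1 | intermediate
9 | (S)-6-[(E)-2-(4-methoxybenzyloxy)ethenyl]-6-methyl-2-[(triisopropylsilyloxy)methyl]cyclohex-2-en-1-one | O=C1C(CO[Si](C(C)C)(C(C)C)C(C)C)=CCC[C@@]1(C)/C=C/OCc1ccc(OC)cc1 | intermediate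
10 | 2-bromoprop-2-en-1-ol | OCC(Br)=C | starting material
11 | [(2-bromoprop-2-en-1-yl)oxy](tert-butyl)dimethylsilane | C=C(Br)CO[Si](C)(C)C(C)(C)C | intermediate
12 | (E)-1,2-bis(tributylstannyl)ethene | CCCC[Sn](CCCC)(CCCC)/C=C/[Sn](CCCC)(CCCC)CCCC | starting material
13 | tert-butyldimethyl{[(3E)-2-methylidene-4-(tributylstannyl)but-3-en-1-yl]oxy}silane | CCCC[Sn](CCCC)(CCCC)/C=C/C(=C)CO[Si](C)(C)C(C)(C)C | intermediate
14 | [(1E)-3-[(tert-butyldimethylsilyloxy)methyl]buta-1,3-dien-1-yl]lithium | [Li]/C=C/C(=C)CO[Si](C)(C)C(C)(C)C | intermediate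
15 | (1R,6S)-1-[(1E)-3-[(tert-butyldimethylsilyloxy)methyl]buta-1,3-dien-1-yl]-6-[(E)-2-(4-methoxybenzyloxy)ethenyl]-6-methyl-2-[(triisopropylsilyloxy)methyl]cyclohex-2-en-1-ol | C1CC=C(CO[Si](C(C)C)(C(C)C)C(C)C)[C@@](O)(/C=C/C(=C)CO[Si](C)(C)C(C)(C)C)[C@]1(C)/C=C/OCc1ccc(OC)cc1 | intermediate
16 | potassium (6R,7S)-12-(tert-butyldimethylsilyloxy)-6-(4-methoxybenzyloxy)-14-(triisopropylsilyloxy)germacra-1(10)Z,4E,8Z,11(13)-tetraen-9-olate (C7 and C10 trans on C8=C9) | C1/C(C)=C/[C@@H](OCc2ccc(OC)cc2)[C@H](C(=C)CO[Si](C)(C)C(C)(C)C)/C=C([O-])/C(CO[Si](C(C)C)(C(C)C)C(C)C)=C\C1.[K+] | intermediate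
17 | (6R,7R,8R)-12-(tert-butyldimethylsilyloxy)-8-hydroxy-6-(4-methoxybenzyloxy)-14-(triisopropylsilyloxy)germacra-1(10)Z,4E,11(13)-trien-9-one | C1/C(C)=C/[C@@H](OCc2ccc(OC)cc2)[C@H](C(=C)CO[Si](C)(C)C(C)(C)C)[C@@H](O)C(=O)/C(CO[Si](C(C)C)(C(C)C)C(C)C)=C\C1 | intermediate
18 | (E)-2-methylbut-2-en-1-ol | C/C=C(\C)CO | starting material
19 | [(2R,3R)-2,3-dimethyloxiran-2-yl]methanol | OC[C@@]1(C)O[C@@H]1C | intermediate
20 | (2S,3R)-2,3-dimethyloxirane-2-carboxylic acid | OC(=O)[C@@]1(C)O[C@@H]1C | intermediate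
21 | (2R,3S)-3-chloro-2-hydroxy-2-methylbutanoic acid | OC(=O)[C@@](C)(O)[C@H](C)Cl | intermediate
22 | triethylsilyl (2R,3S)-3-chloro-2-methyl-2-(triethylsilyloxy)butanoate | CC[Si](CC)(CC)OC(=O)[C@@](C)(O[Si](CC)(CC)CC)[C@H](C)Cl | intermediate
23 | (2R,3S)-3-chloro-2-methyl-2-(triethylsilyloxy)butanoic acid | OC(=O)[C@@](C)(O[Si](CC)(CC)CC)[C@H](C)Cl | intermediate
24 | (2R,3S)-3-chloro-2-methyl-2-(triethylsilyloxy)butanoic 2,4,6-trichlorobenzoic anhydride | Clc1cc(Cl)c(C(=O)OC(=O)[C@@](C)(O[Si](CC)(CC)CC)[C@H](C)Cl)c(Cl)c1 | intermediate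
25 | (6R,7S,8R)-12-(tert-butyldimethylsilyloxy)-8-[(2R,3S)-3-chloro-2-methyl-2-(triethylsilyloxy)butanoyloxy]-6-(4-methoxybenzyloxy)-14-(triisopropylsilyloxy)germacra-1(10)Z,4E,11(13)-trien-9-one | C1/C(C)=C/[C@@H](OCc2ccc(OC)cc2)[C@H](C(=C)CO[Si](C)(C)C(C)(C)C)[C@@H](OC(=O)[C@@](C)(O[Si](CC)(CC)CC)[C@H](C)Cl)C(=O)/C(CO[Si](C(C)C)(C(C)C)C(C)C)=C\C1 | intermediate
26 | (6R,7S,8R,9S)-12-(tert-butyldimethylsilyloxy)-8-[(2R,3S)-3-chloro-2-methyl-2-(triethylsilyloxy)butanoyloxy]-6-(4-methoxybenzyloxy)-14-(triisopropylsilyloxy)germacra-1(10)Z,4E,11(13)-trien-9-ol | C1/C(C)=C/[C@@H](OCc2ccc(OC)cc2)[C@H](C(=C)CO[Si](C)(C)C(C)(C)C)[C@@H](OC(=O)[C@@](C)(O[Si](CC)(CC)CC)[C@H](C)Cl)[C@@H](O)/C(CO[Si](C(C)C)(C(C)C)C(C)C)=C\C1 | intermediate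
27 | (6R,7S,8R,9S)-9-acetoxy-12-(tert-butyldimethylsilyloxy)-8-[(2R,3S)-3-chloro-2-methyl-2-(triethylsilyloxy)butanoyloxy]-6-(4-methoxybenzyloxy)-14-(triisopropylsilyloxy)germacra-1(10)Z,4E,11(13)-triene | C1/C(C)=C/[C@@H](OCc2ccc(OC)cc2)[C@H](C(=C)CO[Si](C)(C)C(C)(C)C)[C@@H](OC(=O)[C@@](C)(O[Si](CC)(CC)CC)[C@H](C)Cl)[C@@H](OC(C)=O)/C(CO[Si](C(C)C)(C(C)C)C(C)C)=C\C1 | intermediate
28 | (6R,7S,8R,9S)-9-acetoxy-12-(tert-butyldimethylsilyloxy)-8-[(2R,3S)-3-chloro-2-methyl-2-(triethylsilyloxy)butanoyloxy]-14-(triisopropylsilyloxy)germacra-1(10)Z,4E,11(13)-trien-6-ol | C1/C(C)=C/[C@@H](O)[C@H](C(=C)CO[Si](C)(C)C(C)(C)C)[C@@H](OC(=O)[C@@](C)(O[Si](CC)(CC)CC)[C@H](C)Cl)[C@@H](OC(C)=O)/C(CO[Si](C(C)C)(C(C)C)C(C)C)=C\C1 | intermediate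
29 | (6R,7S,8R,9S)-9-acetoxy-8-[(2R,3S)-3-chloro-2-hydroxy-2-methylbutanoyloxy]germacra-1(10)Z,4E,11(13)-triene-6,12,14-triol | C1/C(C)=C/[C@@H](O)[C@H](C(=C)CO)[C@@H](OC(=O)[C@@](C)(O)[C@H](C)Cl)[C@@H](OC(C)=O)/C(CO)=C\C1 | intermediate
30 | (6R,7S,8R,9S)-9-acetoxy-8-[(2R,3S)-3-chloro-2-hydroxy-2-methylbutanoyloxy]-14-oxogermacra-1(10)E,4E,11(13)-trien-12,6-olide | C1/C(C)=C/[C@H]2OC(=O)C(=C)[C@@H]2[C@@H](OC(=O)[C@@](C)(O)[C@H](C)Cl)[C@@H](OC(C)=O)/C(C=O)=C\C1 | intermediate
31 | (6R,7S,8R,9S)-9-acetoxy-8-[(2R,3S)-3-chloro-2-hydroxy-2-methylbutanoyloxy]germacra-1(10)E,4E,11(13)-trien-12,6-olid-14-oic acid | C1/C(C)=C/[C@H]2OC(=O)C(=C)[C@@H]2[C@@H](OC(=O)[C@@](C)(O)[C@H](C)Cl)[C@@H](OC(C)=O)/C(C(=O)O)=C\C1 | intermediate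
32 | methyl (6R,7S,8R,9S)-9-acetoxy-8-[(2R,3S)-3-chloro-2-hydroxy-2-methylbutanoyloxy]germacra-1(10)E,4E,11(13)-trien-12,6-olid-14-oate | C1/C(C)=C/[C@H]2OC(=O)C(=C)[C@@H]2[C@@H](OC(=O)[C@@](C)(O)[C@H](C)Cl)[C@@H](OC(C)=O)/C(C(=O)OC)=C\C1 | intermediate
33 | methyl (4R,5R,6S,7R,8R,9S)-9-acetoxy-8-[(2R,3S)-3-chloro-2-hydroxy-2-methylbutanoyloxy]-4,5-epoxygermacra-1(10)E,11(13)-dien-12,6-olid-14-oate | C=C1C(=O)O[C@H]2[C@H]1[C@@H](OC(=O)[C@@](C)(O)[C@H](C)Cl)[C@@H](OC(C)=O)/C(C(=O)OC)=C\CC[C@@]1(C)O[C@H]21 | target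

## Step count and risks

Total: 22 steps. Longest linear sequence: 16 steps (steps 1–6, 9, 10, 15–22). The stannane (steps 7–8) and the side-chain acid (steps 11–14) are made in parallel.

**Step 10 (key step).** The most likely failure is loss of facial control in the oxygen transfer, because the ten-membered enolate can flip its C8=C9 plane through the ring before it is trapped. Proton exchange between enolate and product would lower conversion as well. Fallback: starting from 15, the same operation would then give mainly the 8-epimeric ketol F1. Its hydroxyl is converted into the triflate F2 (Tf2O, 2,6-lutidine, CH2Cl2, −78 °C). The triflate is displaced by the caesium carboxylate F3 (from 23 and Cs2CO3) in MeCN with 18-crown-6; SN2 at the α-keto carbon inverts C8 and installs the side chain, returning to the route at 25.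

**Step 9.** The addition may discriminate poorly between the two faces of the hindered carbonyl, or the reagent may deprotonate C2 instead of adding. Fallback: starting from 11 and 9, the alkene is built in two stages through a slimmer nucleophile. Sonogashira coupling of 11 with ethynyltrimethylsilane (PdCl2(PPh3)2, CuI, Et3N) gives the silylated enyne F4, and K2CO3 in MeOH frees the enyne F5. Its lithium acetylide (n-BuLi, THF, −78 °C) adds axially to 9, anti to the pseudo-axial C4 substituent, and gives the propargylic alcohol F6. Hydroxyl-directed trans-hydroalumination with NaAlH2(OCH2CH2OMe)2 (THF, 0 °C) gives the E alkene and returns to the route at 15.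

**Step 16.** Hydride may be delivered to the inner face if the enone adopts another conformation, and the C8 ester may migrate to the new alkoxide. Fallback: starting from 25, if the 9-epimeric alcohol F7 is the main product, it is treated with acetic acid under Mitsunobu conditions (PPh3, diisopropyl azodicarboxylate, toluene, 0 °C). This inverts C9 and installs the acetate in one operation, returning to the route at 27.

**Step 3.** Transmetalation of the neopentyl-type alkenylboronate to copper may be slow, so that protodeboronation or loss of E geometry competes. Fallback: starting from 4, Takai iodo-olefination (CHI3, CrCl2, THF) gives the E alkenyl iodide F8. Ullmann-type C–O coupling with 4-methoxybenzyl alcohol (CuI cat., 3,4,7,8-tetramethyl-1,10-phenanthroline, Cs2CO3, toluene, 80 °C) retains the geometry and returns to the route at 6.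

**Step 1.** An achiral silyl Lewis acid released from the diene may catalyse a background cycloaddition and erode the enantioselectivity, or the diene may decompose. Fallback: starting from 1 and 2, the uncatalysed thermal cycloaddition (toluene, 80 °C) gives the racemic cis silyl ether F9, hydrolysed (1 M HCl, THF) to the racemic hydroxy aldehyde F10. Lipase-mediated acylation (Burkholderia cepacia lipase, vinyl acetate, t-BuOMe) should, by the empirical rule for secondary alcohols, esterify the (2R) enantiomer to acetate F11. The unreacted alcohol is 4, where the route is rejoined.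

## Further compounds

F1 | step 10 | (6R,7R,8S)-12-(tert-butyldimethylsilyloxy)-8-hydroxy-6-(4-methoxybenzyloxy)-14-(triisopropylsilyloxy)germacra-1(10)Z,4E,11(13)-trien-9-one (8-epimer of 17) | C1/C(C)=C/[C@@H](OCc2ccc(OC)cc2)[C@H](C(=C)CO[Si](C)(C)C(C)(C)C)[C@H](O)C(=O)/C(CO[Si](C(C)C)(C(C)C)C(C)C)=C\C1
F2 | step 10 | (6R,7S,8S)-12-(tert-butyldimethylsilyloxy)-6-(4-methoxybenzyloxy)-9-oxo-14-(triisopropylsilyloxy)germacra-1(10)Z,4E,11(13)-trien-8-yl trifluoromethanesulfonate | C1/C(C)=C/[C@@H](OCc2ccc(OC)cc2)[C@H](C(=C)CO[Si](C)(C)C(C)(C)C)[C@H](OS(=O)(=O)C(F)(F)F)C(=O)/C(CO[Si](C(C)C)(C(C)C)C(C)C)=C\C1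
F3 | step 10 | caesium (2R,3S)-3-chloro-2-methyl-2-(triethylsilyloxy)butanoate | [Cs+].[O-]C(=O)[C@@](C)(O[Si](CC)(CC)CC)[C@H](C)Cl
F4 | step 9 | tert-butyldimethyl{[2-methylidene-4-(trimethylsilyl)but-3-yn-1-yl]oxy}silane | C=C(CO[Si](C)(C)C(C)(C)C)C#C[Si](C)(C)C
F5 | step 9 | tert-butyldimethyl[(2-methylidenebut-3-yn-1-yl)oxy]silane | C=C(CO[Si](C)(C)C(C)(C)C)C#C
F6 | step 9 | (1S,6S)-1-{3-[(tert-butyldimethylsilyloxy)methyl]but-3-en-1-yn-1-yl}-6-[(E)-2-(4-methoxybenzyloxy)ethenyl]-6-methyl-2-[(triisopropylsilyloxy)methyl]cyclohex-2-en-1-ol | C1CC=C(CO[Si](C(C)C)(C(C)C)C(C)C)[C@@](O)(C#CC(=C)CO[Si](C)(C)C(C)(C)C)[C@]1(C)/C=C/OCc1ccc(OC)cc1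
F7 | step 16 | (6R,7S,8R,9R)-12-(tert-butyldimethylsilyloxy)-8-[(2R,3S)-3-chloro-2-methyl-2-(triethylsilyloxy)butanoyloxy]-6-(4-methoxybenzyloxy)-14-(triisopropylsilyloxy)germacra-1(10)Z,4E,11(13)-trien-9-ol (9-epimer of 26) | C1/C(C)=C/[C@@H](OCc2ccc(OC)cc2)[C@H](C(=C)CO[Si](C)(C)C(C)(C)C)[C@@H](OC(=O)[C@@](C)(O[Si](CC)(CC)CC)[C@H](C)Cl)[C@H](O)/C(CO[Si](C(C)C)(C(C)C)C(C)C)=C\C1
F8 | step 3 | (1S,6S)-6-[(E)-2-iodoethenyl]-6-methylcyclohex-2-en-1-ol | O[C@H]1C=CCC[C@@]1(C)/C=C/I
F9 | step 1 | racemic cis-1-methyl-2-(trimethylsilyloxy)cyclohex-3-ene-1-carbaldehyde | C[Si](C)(C)O[C@H]1C=CCC[C@@]1(C)C=O.C[Si](C)(C)O[C@@H]1C=CCC[C@]1(C)C=O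
F10 | step 1 | racemic cis-2-hydroxy-1-methylcyclohex-3-ene-1-carbaldehyde | O[C@H]1C=CCC[C@@]1(C)C=O.O[C@@H]1C=CCC[C@]1(C)C=O
F11 | step 1 | (1R,6S)-6-formyl-6-methylcyclohex-2-en-1-yl acetate (acetate of the enantiomer of 4) | CC(=O)O[C@@H]1C=CCC[C@]1(C)C=O
A1 | alternative 1 | methyl (2Z,6E,10E)-2-(bromomethyl)-4,5-bis(tert-butyldimethylsilyloxy)-6-(methoxycarbonyl)-10-methyl-12-oxododeca-2,6,10-trienoate, C8/C9 configured as in the target | O=C/C=C(\C)CC/C=C(C(=O)OC)\[C@H](O[Si](C)(C)C(C)(C)C)[C@H](O[Si](C)(C)C(C)(C)C)/C=C(\CBr)C(=O)OC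
A2 | alternative 2 | methyl (2Z,6E)-7-{3-[1-(tert-butyldimethylsilyloxy)-2-oxoethyl]-4-methylidene-5-oxooxolan-2-yl}-2-iodo-6-methylhepta-2,6-dienoate, C6/C7/C8 configured as in the target | O=C[C@H](O[Si](C)(C)C(C)(C)C)[C@H]1C(=C)C(=O)O[C@@H]1/C=C(\C)CC/C=C(\I)C(=O)OC
A3 | alternative 3 | parthenolide (4,5-epoxygermacra-1(10)E,11(13)-dien-12,6-olide) | C1[C@@]2(C)O[C@@H]2[C@H]3OC(=O)C(=C)[C@@H]3CC/C(C)=C/C1
A4 | alternative 3 | 14-hydroxyparthenolide with C2 and C9 cis on C1=C10 | C1[C@@]2(C)O[C@@H]2[C@H]3OC(=O)C(=C)[C@@H]3CC/C(CO)=C\C1
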